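**Assumptions (one line each)**
- β-Eudesmol (8) is the natural (+)-enantiomer, 5α-H, 10β-Me, 7β-C(CH3)2OH, bought from a natural-product supplier.
- "Obovatol" (7) is 5-allyl-3-(4-allylphenoxy)benzene-1,2-diol. I did not check this against the literature, but it is the aglycone that matches the target.
- The target's C4 ether has O on the α face and CH3 on the β face, syn to the 10β-methyl. I assume this comes from kinetic O-attack anti to the angular methyl.

**Retrosynthesis**
1. The tertiary C4–O bond is made last by Markovnikov hydroalkoxylation of the exocyclic C4=C15 alkene of β-eudesmol (8) with obovatol (7). The decalin comes from the chiral pool, so no ring is formed in the route, and the C5, C7 and C10 stereocentres are never touched.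
2. Obovatol (7) comes from BBr3 demethylation of the methyl ether 6, which is built by Chan–Lam O-arylation of catechol 3 with 4-allylphenylboronic acid (5).
3. Catechol 3 comes from Dakin oxidation of 5-allyl-o-vanillin (2), which is made by ortho-formylation of eugenol (1).

**Route**

**Step 1**
Reactants: 1 (eugenol, 4-allyl-2-methoxyphenol)
Product: 2 (5-allyl-2-hydroxy-3-methoxybenzaldehyde)
Conditions: (CH2O)n, MgCl2, Et3N, THF, reflux
Reagents that add atoms: paraformaldehyde, C=O (the CHO carbon)
Why: Casnati–Skattebøl ortho-formylation via a magnesium phenoxide occurs only at C6, because the other ortho position carries OMe.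

**Step 2**
Reactants: 2
Product: 3 (5-allyl-3-methoxybenzene-1,2-diol)
Conditions: 30% H2O2, aq. NaOH, MeOH, 0 °C → rt; acidify under N2 with Na2S2O4
Reagents that add atoms: hydrogen peroxide, OO (one O is inserted)
Why: Dakin oxidation of an o-hydroxybenzaldehyde replaces CHO with OH by aryl migration. The isolated allyl groups survive.

**Step 3**
Reactants: 4 (1-allyl-4-bromobenzene)
Product: 5 ((4-allylphenyl)boronic acid)
Conditions: Mg, THF; then B(OMe)3, −78 °C → rt; aq. HCl
Reagents that add atoms: trimethyl borate, COB(OC)OC (supplies B); water, O (hydrolysis to B(OH)2)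
Why: Grignard formation and borylation (borate trapping, then hydrolysis). The allyl group is inert under these conditions.

**Step 4**
Reactants: 3 (5-allyl-3-methoxycatechol) and 5 ((4-allylphenyl)boronic acid)
Product: 6 (4-allyl-2-(4-allylphenoxy)-6-methoxyphenol)
Conditions: Cu(OAc)2 (1.5 equiv), pyridine, 4 Å MS, CH2Cl2, air, rt
Reagents that add atoms: none
Why: Chan–Lam O-arylation goes at the less hindered, distal OH. The central OH is flanked by OMe and OH and is H-bonded to the OMe, so it reacts much more slowly.

**Step 5**
Reactants: 6
Product: 7 (obovatol, 5-allyl-3-(4-allylphenoxy)benzene-1,2-diol)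
Conditions: BBr3 (3 equiv), CH2Cl2, −78 → 0 °C; aq. NaHCO3 quench
Reagents that add atoms: none (the methyl is lost as MeBr)
Why: BBr3 cleaves the aryl methyl ether, helped by chelation to the neighbouring OH. The diaryl ether and the unactivated allyl groups survive at low temperature.

**Step 6**
Reactants: 7 (obovatol, 1.5 equiv) and 8 ((+)-β-eudesmol)
Product: 9 (eudesobovatol A)
Conditions: TfOH (5 mol %), 4 Å MS, CH2Cl2, 0 °C, short reaction time
Reagents that add atoms: none (catalytic acid only; both partners are reactants)
Why: Acid-catalysed Markovnikov hydroalkoxylation. Protonation of the 1,1-disubstituted exocyclic alkene gives the C4 tertiary cation. The less hindered OH of obovatol (the one distal to the OAr group) then traps it. Attack on the α face, anti to the axial 10β-methyl, sets the 4α-OAr/4β-CH3 configuration. The 1,1-disubstituted alkene is far more basic than the two allyl alkenes, so it reacts selectively, and the C11 tertiary alcohol is untouched at low temperature.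

**Compound list**

| # | Name | SMILES | Role |
|---|---|---|---|
| 1 | Eugenol | C=CCc1ccc(O)c(OC)c1 | starting material |
| 2 | 5-Allyl-2-hydroxy-3-methoxybenzaldehyde | C=CCc1cc(C=O)c(O)c(OC)c1 | intermediate |
| 3 | 5-Allyl-3-methoxybenzene-1,2-diol | C=CCc1cc(O)c(O)c(OC)c1 | intermediate |
| 4 | 1-Allyl-4-bromobenzene | C=CCc1ccc(Br)cc1 | starting material |
| 5 | (4-Allylphenyl)boronic acid | C=CCc1ccc(B(O)O)cc1 | intermediate |
| 6 | 4-Allyl-2-(4-allylphenoxy)-6-methoxyphenol | C=CCc1ccc(Oc2cc(CC=C)cc(OC)c2O)cc1 | intermediate |
| 7 | Obovatol | C=CCc1ccc(Oc2cc(CC=C)cc(O)c2O)cc1 | intermediate |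
| 8 | (+)-β-Eudesmol | C[C@]12CCCC(=C)[C@@H]1C[C@@H](CC2)C(C)(C)O | starting material |
| 9 | Eudesobovatol A | C=CCc1ccc(Oc2cc(CC=C)cc(O[C@]3(C)CCC[C@]4(C)CC[C@@H](C(C)(C)O)C[C@H]43)c2O)cc1 | target |

**Total steps:** 6, counting the boronic acid preparation.
**Longest linear sequence:** 5 steps (1 → 2 → 3 → 6 → 7 → 9).

**Three steps most likely to fail**
1. **Step 6, hydroalkoxylation.** Risks are C-alkylation of the electron-rich catechol, isomerisation of β-eudesmol to endocyclic alkenes, 4,11-ether formation, and reversible epimerisation at C4.
   - Fallback: retention-based C–O coupling. Hydrate β-eudesmol to the 4,11-diols, isolate the 4α-alcohol, and couple its tertiary alkoxide with a protected 2-bromo-pyrogallol arene using Pd/biaryl-phosphine C–O coupling. The diaryl ether then has to be installed afterwards.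
2. **Step 4, Chan–Lam regioselectivity.** The catechol may chelate copper, giving poor yield or arylation at the central OH.
   - Fallback: metal-free arylation of the distal phenoxide with (4-allylphenyl)(mesityl)iodonium triflate and t-BuOK in toluene, which is sterically controlled and involves no copper.
3. **Step 5, BBr3 demethylation.** Adventitious HBr could add to the allyl groups or cleave the diaryl ether.
   - Fallback: nucleophilic SN2 demethylation with NaSEt in DMF at 120 °C, which involves no Lewis or Brønsted acid.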